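**Plan**

- The hard part is the fully substituted, unsymmetrical furan-2,5-dione (chain on C3, methyl on C4) joined through 14 CH2 groups to a lone (S)-carbinol that no ring-forming step can control.
- Enabling feature: ring C3=C4 with its two cis carboxyl carbons C2 and C5 (and O1) is a 2-alkyne plus two CO2, and a cis-dialkylmaleic diacid closes to the anhydride by itself. The unbranched (CH2)14 tether also lets a triple bond be walked along it.
- Retrosynthesis: cut ring bonds C2–C3 and C4–C5 to give (S)-nonadec-17-yn-2-yl acetate and 2 CO2; cut the alkyne–CH3 bond; move the triple bond back from C17 to C3 (retro-zipper); cut C4–C5 of the propargylic alcohol to give (S)-but-3-yn-2-ol and 1-bromotetradecane.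
- Forward: C4 + C14 acetylide alkylation joins the chain; a KAPA zipper moves the alkyne 14 positions to the far terminus; C-methylation and O-acetylation follow; the anhydride ring is built last on the alkyne by Ni-catalysed reductive double carboxylation.
- Stereochemistry: the single (S) center is bought in (S)-but-3-yn-2-ol and is never touched (shielded as its alkoxide during the zipper, acetylated with retention).

Key step: step 5

Remark: the target is read as 3-[(15S)-15-acetoxyhexadecyl]-4-methylfuran-2,5-dione, with 14 CH2 groups between ring C3 and the stereocenter. Metal salts of a product that are only protonated on aqueous work-up are treated as the product and are not numbered.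

**Route**

Step 1
Reactants: 1 (S)-but-3-yn-2-ol; 2 1-bromotetradecane
Product: 4 (2S)-octadec-3-yn-2-ol, via dilithiated butynol 3 (not isolated)
Conditions: n-BuLi (2.1 equiv), THF, −78 → −20 °C; then 2 (0.9 equiv), DMPU, −20 °C → rt; H2O
Reagents that add atoms: none
Why: Double deprotonation gives the O,C-dilithio species, whose acetylide carbon is by far the better nucleophile and displaces bromide from the primary bromide 2 (SN2 acetylide alkylation of a propargylic alcohol dianion), while the carbinol C–H is not acidic under these conditions, so the (S) center of 1 should pass into 4 unchanged.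

Step 2
Reactants: 4 (2S)-octadec-3-yn-2-ol
Product: 5 (2S)-octadec-17-yn-2-ol
Conditions: KH (5 equiv), H2N(CH2)3NH2, rt (forms KAPA); then 4, THF, 0 °C → rt; H2O, 0 °C
Reagents that add atoms: none
Why: Alkyne zipper reaction: KAPA moves the triple bond by repeated propargyl–allenyl proton shifts along the unbranched chain and all positional isomers drain irreversibly into the terminal potassium acetylide, whereas C2 is shielded as its potassium alkoxide, so the alkyne can only leave C3 towards C18 and the (S) configuration should be retained, as is known for secondary propargylic alcohols.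

Step 3
Reactants: 5 (2S)-octadec-17-yn-2-ol
Product: 7 (2S)-nonadec-17-yn-2-ol, via dilithiated octadecynol 6 (not isolated)
Conditions: n-BuLi (2.1 equiv), THF, −78 → 0 °C; MeI (1.05 equiv), DMPU, −78 °C → rt; H2O
Reagents that add atoms: iodomethane, CI
Why: The dilithio species is methylated at the acetylide carbon (SN2 alkylation of a lithium acetylide), the aggregated lithium alkoxide being much slower towards one equivalent of MeI at low temperature, and the remote stereocenter is not involved.

Step 4
Reactants: 7 (2S)-nonadec-17-yn-2-ol
Product: 8 (2S)-nonadec-17-yn-2-yl acetate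
Conditions: Ac2O, pyridine, DMAP (cat.), CH2Cl2, 0 °C → rt
Reagents that add atoms: acetic anhydride, CC(=O)OC(C)=O
Why: DMAP-catalysed O-acylation (via the N-acetylpyridinium ion) esterifies the secondary alcohol without breaking the C2–O bond, so the (S) configuration is retained and the target's acetate is in place before the ring is made.

Step 5
Reactants: 8 (2S)-nonadec-17-yn-2-yl acetate
Product: 10 3-[(15S)-15-acetoxyhexadecyl]-4-methylfuran-2,5-dione, via (Z)-maleic diacid 9 (not isolated)
Conditions: Ni(acac)2 (10 mol %), 2,2′-bipyridine (10 mol %), Zn powder (3 equiv), MgBr2 (3 equiv), 4 Å MS, CO2 (1 atm), DMF, rt; then 3 M HCl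
Reagents that add atoms: carbon dioxide, O=C=O
Why: Ni(0)(bpy) couples the C17≡C18 triple bond of 8 with CO2 by oxidative cyclisation to a five-membered oxanickelacyclopentenone; reduction by Zn and activation by MgBr2 then let a second CO2 insert into the Ni–C(sp2) bond with retention of the cis geometry, releasing the (Z)-butenedioate as its Mg/Zn salt and returning Ni(0). The closest known reaction type is the nickel-catalysed reductive double carboxylation of internal alkynes with CO2 (Zn, MgBr2), which converts internal alkynes into maleic anhydrides. On acidification the free diacid 9, whose carboxyl groups are held cis on a tetrasubstituted alkene, should close the furan-2,5-dione ring by 5-exo-trig acyl substitution with loss of water, as dialkylmaleic acids do spontaneously. No stereocenter is formed, the acetate-bearing center 14 CH2 groups away is not touched, and regiochemistry is irrelevant because both alkyne carbons are carboxylated, which is why the unsymmetrical methyl/alkyl substitution pattern poses no regiocontrol problem. The selectivity needed is double over single carboxylation (protonolysis after the first CO2) and over alkyne oligomerisation; rigorously dry conditions (4 Å MS), the CO2 atmosphere, the MgBr2 additive and dilution should secure it, and the secondary alkyl acetate is inert to Ni(0)/Zn at room temperature.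

**Compound list**

1 | (S)-but-3-yn-2-ol | C[C@H](O)C#C | starting material
2 | 1-bromotetradecane | CCCCCCCCCCCCCCBr | starting material
3 | dilithium salt of 1 (O,C-dilithiated but-3-yn-2-ol) | C[C@H]([O-])C#[C-].[Li+].[Li+] | intermediate
4 | (2S)-octadec-3-yn-2-ol | C[C@H](O)C#CCCCCCCCCCCCCCC | intermediate
5 | (2S)-octadec-17-yn-2-ol | C[C@H](O)CCCCCCCCCCCCCCC#C | intermediate
6 | dilithium salt of 5 (O,C-dilithiated octadec-17-yn-2-ol) | C[C@H]([O-])CCCCCCCCCCCCCCC#[C-].[Li+].[Li+] | intermediate
7 | (2S)-nonadec-17-yn-2-ol | C[C@H](O)CCCCCCCCCCCCCCC#CC | intermediate
8 | (2S)-nonadec-17-yn-2-yl acetate | C[C@H](OC(C)=O)CCCCCCCCCCCCCCC#CC | intermediate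
9 | (2Z)-2-[(15S)-15-acetoxyhexadecyl]-3-methylbut-2-enedioic acid | C[C@H](OC(C)=O)CCCCCCCCCCCCCC/C(C(=O)O)=C(\C)C(=O)O | intermediate
10 | 3-[(15S)-15-acetoxyhexadecyl]-4-methylfuran-2,5-dione | CC(=O)O[C@@H](C)CCCCCCCCCCCCCCC1=C(C)C(=O)OC1=O | target

**Summary**

Total step count: 5. Longest linear sequence: 5 steps.

**Steps most likely to fail**

1. Step 5. The catalytic cycle may stop after the first CO2 (protonolysis of the nickelalactone, i.e. hydrocarboxylation), or the unactivated dialkyl alkyne may cyclise too slowly and oligomerise instead. The fallback sets out from 5 and comes back at 10, and replaces ring construction by a decarboxylative radical addition to a preformed anhydride.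
   - Acetylation of 5 (Ac2O, pyridine, DMAP) would give (2S)-octadec-17-yn-2-yl acetate F1.
   - Oxidative cleavage of the terminal alkyne (RuCl3 cat., NaIO4, CCl4/MeCN/H2O) would give (16S)-16-acetoxyheptadecanoic acid F2, one carbon shorter.
   - DCC coupling with N-hydroxypyridine-2-thione would give the Barton ester 2-thioxopyridin-1(2H)-yl (16S)-16-acetoxyheptadecanoate F3.
   - Visible-light photolysis of F3 with excess citraconic anhydride (3-methylfuran-2,5-dione) should decarboxylate it, add the primary radical to the unsubstituted alkene carbon and transfer the thiopyridyl group, giving (2S)-16-[4-methyl-2,5-dioxo-4-(pyridin-2-ylsulfanyl)oxolan-3-yl]hexadecan-2-yl acetate F4 as a diastereomer mixture.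
   - β-Elimination of pyridine-2-thiol (Et3N, or mCPBA then gentle warming) would give 10.

2. Step 2. Configuration at C2 may erode in the strongly basic medium, or migration may stall at internal positions over the 14-carbon walk. The fallback sets out from 4 and comes back at 5, and moves the source of enantiopurity from retention to enzymatic kinetic resolution after the isomerisation.
   - 4 would be isomerised under forcing conditions (excess KAPA, longer time, 50–60 °C) without regard to ee.
   - The crude terminal alkynol would be treated with Candida antarctica lipase B and vinyl acetate in hexane/MTBE. The (R)-enantiomer should be acetylated selectively to (2R)-octadec-17-yn-2-yl acetate F5, which is removed by chromatography, leaving (S)-5.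

3. Step 1. The dianion may react poorly with the long-chain bromide (aggregation, competing E2 elimination or O-alkylation). The fallback sets out from 2 and comes back at 4; it forms the C2–C3 bond instead of C4–C5 and sets the stereocenter by catalyst control.
   - 2 with lithium acetylide–ethylenediamine complex in DMSO would give hexadec-1-yne F6.
   - Lithiation of F6 (n-BuLi, THF, −78 °C) and acylation with N-methoxy-N-methylacetamide would give octadec-3-yn-2-one F7.
   - Asymmetric transfer hydrogenation of F7 with RuCl[(S,S)-TsDPEN](p-cymene) in i-PrOH should give the (S)-propargylic alcohol 4.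

**Further compounds**

F1 | step 5 | (2S)-octadec-17-yn-2-yl acetate | C[C@H](OC(C)=O)CCCCCCCCCCCCCCC#C
F2 | step 5 | (16S)-16-acetoxyheptadecanoic acid | C[C@H](OC(C)=O)CCCCCCCCCCCCCCC(=O)O
F3 | step 5 | 2-thioxopyridin-1(2H)-yl (16S)-16-acetoxyheptadecanoate | C[C@H](OC(C)=O)CCCCCCCCCCCCCCC(=O)ON1C=CC=CC1=S
F4 | step 5 | (2S)-16-[4-methyl-2,5-dioxo-4-(pyridin-2-ylsulfanyl)oxolan-3-yl]hexadecan-2-yl acetate | C[C@H](OC(C)=O)CCCCCCCCCCCCCCC1C(=O)OC(=O)C1(C)Sc1ccccn1
F5 | step 2 | (2R)-octadec-17-yn-2-yl acetate | C[C@@H](OC(C)=O)CCCCCCCCCCCCCCC#C
F6 | step 1 | hexadec-1-yne | C#CCCCCCCCCCCCCCC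
F7 | step 1 | octadec-3-yn-2-one | CC(=O)C#CCCCCCCCCCCCCCC
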